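Compare two times in each flask: the time it is given and the time its catalyst needs to clear the charge.

| flask | starting material | second substrate | gas | free catalyst | remark | time |
|---|---|---|---|---|---|---|
| east | 0.050 M | 0.050 M | 13 mM (held) | 36 µM | run made earlier |  |
| north-east | 0.050 M | 0.050 M | 13 mM (held) | 58 µM | run made earlier |  |
| south-west | 0.050 M | 0.074 M | 13 mM (held) | 25 µM | run made earlier |  |
| elm | 0.050 M | 0.0500 M | 13 mM (held) | 25 µM |  | 25 min |
| birch | 0.050 M | 0.100 M | 13 mM (held) | 40 µM |  | 80 min |

- east (time / min: target / %, starting material / %): 3.00: 11.5, 88.1; 6.00: 24.3, 75.1; 10.0: 43.2, 57.6; 12.0: 51.8, 48.2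
- north-east (time / min: target / %, starting material / %): 1.00: 4.4, 95.4; 2.50: 14.0, 85.9; 5.00: 30.8, 69.9; 12.0: 74.1, 26.4
- south-west (time / min: target / %, starting material / %): 3.00: 6.6, 93.2; 6.00: 14.1, 85.5; 10.0: 24.9, 74.4; 12.0: 30.7, 69.0

(readings scatter by 0.3 percentage points)

- the analysis behind the earlier runs scatters by 0.3 percentage points, standard deviation
- at the start none of the gas is in solution

* which one finishes higher in amount of target, in percent of the starting material charged ("neither" within 2 percentage points) (elm / birch / neither)
* amount of target at the end, in percent of the starting material charged, elm
* amount of target at the end, in percent of the starting material charged, birch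

Start with the lag. None of the gas is in solution at the start, and the steady line of the east run runs back to zero target at 0.698 min. That is short against the next rung.

Next take the steady slope of the east run from 6.00 min to 12.0 min. Its inverse is the clearing time, the time to turn the whole charge into target at that slope: 21.8 min. As a first count, with the other charges fixed, scale it as one over c(free catalyst). Elm has the starting material and second substrate of the east run, so its clearing time is 31.4 min. Elm's time after the lag covers 77.3% of that.

The south-west run, richer in second substrate, reads 36.1 min at 25 µM. Scaled to birch's catalyst, this gives 22.6 min. Per catalyst, the south-west run is slower than the east run, and birch holds still more second substrate, so expect longer. Even so, birch is given 3.51 of these times.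

Last comes the tail. The same count for the north-east run gives 83.5%, but the reading is 74.1%, an overshoot of 9.4 percentage points. Take that off elm and commit to 68.0%. Expect birch near completion.

The forecast says birch, with elm at 77% and birch at 96%, and holds that “the second substrate inhibits”. Its elm figure stands above mine.

The flasks give 72.5% for elm and >99.9% for birch, so birch finishes higher.

    starting material + free catalyst ⇌ catalyst intermediate A (K = 15.2 M⁻¹, k = 10100 M⁻¹ min⁻¹)
    reagent + catalyst intermediate A → free catalyst + target (k = 26800 M⁻¹ min⁻¹)
    second substrate + free catalyst ⇌ catalyst intermediate B (K = 433 M⁻¹, k = 11000 M⁻¹ min⁻¹)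
    reagent + catalyst intermediate B → free catalyst + second product (k = 33500 M⁻¹ min⁻¹)
    gas ⇌ reagent, rate k5*(csat - [reagent]) (kL = 4.25 min⁻¹)

Birch stands 5 points below its end value at 33.2 min, earlier than its 80 min. Elm's clearing time of 31.4 min is longer than its 25 min, and elm ends with 28% of the starting material left. The neighbour of birch with 10.0 µM of free catalyst has, scaled from the south-west slope, a clearing time of 90.4 min, longer than the same 80 min, and it ends at 78.1%.

All runs are simulated with constants of no real substance, and the scatter is random.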